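## Analysis of the target

The target is a flavan (2-arylchroman). Ring A is a phloroglucinol-type ring with OMe at C5, H at C6, OH at C7, prenyl at C8 and the ring oxygen O1 on C8a. Ring C is the dihydropyran that holds all three stereocentres, and ring B is a 4-hydroxyphenyl group on C2. The stereocentres C2 (R), C3 (S) and C4 (S) are contiguous: the aryl group and the C3 hydroxyl are trans, the C3 and C4 hydroxyls are cis (4β), so on the half-chair of ring C the C2 and C3 substituents are equatorial and the C4 hydroxyl is axial. The C4 hydroxyl is benzylic to a ring with three oxygen donors and ionises in acid, which leads to epimerisation, elimination or self-condensation. The prenyl group next to the C7 phenol closes to a chroman with acid and to a chromene with oxidants, and the O1–C2 bond can open in base through a ring B quinone methide. The synthesis is hard because the three ring A oxygens must be told apart, the prenyl group must go to C8 and not C6, the axial C4 alcohol is the less accessible epimer, and the last steps may use neither acid nor oxidant. The strategy rests on one feature: the chain ring B–C2–C3(O)–C4 is the carbon skeleton of tyrosine with oxygen in place of nitrogen at C3. C4 is the carboxyl carbon, and C2 is the benzylic CH2 para to the ring B oxygen, the one C–H position of the chain that an oxidant can pick out. A bromine at C8, placed between the two free hydroxyls of the ring A building block, makes that block symmetric and removes every regiochemical question on ring A.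

## Retrosynthetic reasoning

21 back to 20: the four O–Si bonds are cut last. All hydroxyls are carried as silyl ethers so that a single buffered fluoride treatment, neither acidic nor oxidising, ends the synthesis.

20 back to 16 and 17: the C8–CH2 bond of the prenyl group is cut. A prenyl group ortho to a free phenol would not survive the oxidant that closes ring C, so it has to come after that step. A C8 bromide is an inert placeholder that becomes the nucleophile (18, then 19). The forward step has to exchange bromine for metal without disturbing four silyl ethers and alkylate at the primary carbon of 17.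

16 back to 15 and 14: the O4–Si bond and then the C4–H bond are cut, which takes the C4 carbinol back to a ketone. With the C2 and C3 substituents equatorial, a bulky hydride should give the axial alcohol that the target needs. The ketone is also what makes the next disconnections possible: it deactivates ring A toward the oxidant and turns the C4–C4a bond into an aryl ketone bond.

14 back to 13: the O1–C2 bond is cut, so ring C is opened to a dihydrochalcone in which C2 is a plain benzylic CH2. Cutting here, rather than at C2–C3 or C3–C4, keeps the three-carbon chain intact as an aryl-lactic acid unit, so C3 can be bought as a stereocentre. The forward reaction must remove hydride from C2, let the phenol on C8a capture the cation, and set C2 trans to the C3 silyloxy group without touching C3.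

13 back to 12, 11, and then 5 plus 10: after exchange of silyl for hydrogen and hydrogen for acetyl, the C4–C4a bond is cut as a Friedel–Crafts acylation. Arene 5 has only two open positions and they are equivalent, so one regioisomer can form and bromine ends up at C8 with no selectivity to control. The forward step must acylate without racemising the carbon next to the acyl group.

10 back to 9, 8 and 6: the acid chloride comes from the diacetate 9 of hydroxy acid 8, and the C3–O bond of 8 replaces the C–N bond of D-tyrosine (6). The exchange has to run with retention, which the neighbouring carboxylate provides (through 7).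

5 back to 4, 2 and 1: the C–Br bond is cut. Electrophilic bromination of 1 would not distinguish the position between the two hydroxyls from the two positions next to the methoxy group, so bromine is delivered to the lithiated carbon of 3, where two acetal oxygens direct the base.

## Alternatives that were turned down

Alternative 1: The C2–C3 bond and the C3–O bond are made together. The ylide from sulfonium salt A3 (LiN(SiMe3)2) adds to the ring A α-silyloxy aldehyde A2 and the betaine closes to the trans epoxide A1. The C8a phenol is then freed and opens the epoxide at benzylic C2 (6-endo, inversion).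
- For it: the prenyl group is carried from the start, no oxidant is used, there is no late organometallic step, and C4 arrives at the alcohol oxidation level. On these points it is stronger than the chosen route.
- Against it: the stereocentre of A2 lies between an electron-rich arene and an aldehyde and epimerises easily, and A2 itself needs an asymmetric step.
- Against it: the ylide addition must control the trans geometry of the epoxide and the face of the aldehyde at once, with only the modest bias of an α-silyloxy group.
- Against it: A3 is a latent quinone methide, and closing ring C requires one of three aryl silyl ethers to be removed next to an epoxide that opens by itself once ring B is a free phenol.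
- Comparison: the chosen route takes C3 from an amino acid, sets C2 and C4 one at a time on a ring, and frees the cyclising phenol by chelation rather than by selective deprotection.

Alternative 2: The C4–C4a bond is cut. Cathodic reduction with NiBr2 and 4,4'-di-tert-butyl-2,2'-bipyridine converts the N-hydroxyphthalimide ester A5 into a C4 dioxolanyl radical, which nickel joins to the aryl bromide carbon C4a, closing ring C to acetonide A4. The C3–C4 diol comes from (2S,3S)-tartaric acid A6.
- For it: the cis-fused dioxolane forces the 3,4-cis relation whatever the radical does. That is firmer control of C4 than a hydride reduction, and the prenyl group is tolerated.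
- Against it: A5 already needs the O1–C2 ether with defined C2 configuration, an SN2 etherification at a para-oxygenated benzylic carbon with a hindered phenol.
- Against it: the aryl bromide is electron-rich and flanked on both sides, so oxidative addition is slow, while the radical can be reduced or the alkylnickel can lose the β-oxygen.
- Against it: A4 must be opened with acid, which the C4 alcohol and the prenylphenol of the target do not tolerate.
- Comparison: the chosen route ends with fluoride only and reaches its cyclisation precursor in fewer operations.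

Alternative 3: The C4a–C4 and O1–C2 bonds are made in one pot. The titanium phenoxide from resorcinol A8 and ClTi(OiPr)3 adds through its ortho carbon to epoxy aldehyde A9, and the same phenol oxygen opens the epoxide at C2 with inversion, giving A7, one desilylation from the target.
- For it: it is by far the shortest. A8 is symmetric like 5, ring A needs no protecting groups and the prenyl group is in place. If it worked it would beat the chosen route on step count.
- Against it: the C4 configuration depends on whether titanium chelates the epoxide oxygen during the addition.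
- Against it: A9 carries a para-silyloxyphenyl epoxide that ionises or rearranges with Lewis acids.
- Against it: A7 is a 4-hydroxyflavan on a phloroglucinol ring, sitting in a Lewis acidic medium beside nucleophilic A8, the conditions under which such alcohols ionise and are arylated again.
- Comparison: the chosen route is much longer, but each bond is made in its own step and the C4 hydroxyl appears only after all Lewis acid steps are over.

Key step: step 9

Remark: 2-bromo-5-methoxybenzene-1,3-diol (5) is not assumed to be a stock chemical and is made in steps 1–3. Flavan numbering is used for ring positions (ring B primed). TBS = tert-butyldimethylsilyl, TBSO = tert-butyldimethylsilyloxy, MOM = methoxymethyl, DDQ = 2,3-dichloro-5,6-dicyano-1,4-benzoquinone.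

## Route

Step 1
Reactants: 1 5-methoxyresorcinol (5-methoxybenzene-1,3-diol)
Product: 2 1-methoxy-3,5-bis(methoxymethoxy)benzene
Conditions: MOMCl (2.5 equiv), i-Pr2NEt (3 equiv), CH2Cl2, 0 °C → rt
Reagents that add atoms: chloromethyl methyl ether, COCCl
Why: Base-mediated O-alkylation of both phenols; the MOM ethers are inert to butyllithium and serve as the ortho-directing groups for step 2.

Step 2
Reactants: 2 1-methoxy-3,5-bis(methoxymethoxy)benzene
Product: 4 2-bromo-5-methoxy-1,3-bis(methoxymethoxy)benzene, via aryllithium 3 (not isolated)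
Conditions: n-BuLi (1.1 equiv), THF, 0 °C; then BrCCl2CCl2Br (1.2 equiv), −78 °C → rt
Reagents that add atoms: 1,2-dibromo-1,1,2,2-tetrachloroethane, BrC(Cl)(Cl)C(Cl)(Cl)Br
Why: Directed ortho-metalation: the hydrogen between the two MOM ethers is the only one chelated from both sides, so lithiation to 3 and bromine transfer should place bromine there and keep the ring symmetric.

Step 3
Reactants: 4 2-bromo-5-methoxy-1,3-bis(methoxymethoxy)benzene
Product: 5 2-bromo-5-methoxybenzene-1,3-diol
Conditions: HCl (1.25 M in MeOH), 40 °C
Reagents that add atoms: none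
Why: Acid-catalysed acetal exchange with methanol frees both phenols; the aryl bromide and methyl ether are inert, and the two open ring positions of the product are equivalent.

Step 4
Reactants: 6 D-tyrosine
Product: 8 (R)-2-hydroxy-3-(4-hydroxyphenyl)propanoic acid, via α-lactone 7 (not isolated)
Conditions: NaNO2 (1.5 equiv), 1 M aq. H2SO4, 0 °C → rt
Reagents that add atoms: water, O
Why: Diazotisation of the α-amino acid; the carboxylate expels nitrogen with inversion to give α-lactone 7 and water opens it at the same carbon with a second inversion, so the (R) configuration is retained; cold dilute acid limits nitrosation of the phenol ring.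

Step 5
Reactants: 8 (R)-2-hydroxy-3-(4-hydroxyphenyl)propanoic acid
Product: 9 (R)-2-acetoxy-3-(4-acetoxyphenyl)propanoic acid
Conditions: Ac2O (3 equiv), pyridine, 0 °C → rt; then H2O, THF
Reagents that add atoms: acetic anhydride, CC(=O)OC(C)=O
Why: Acetylation of the alcohol and the phenol (the mixed anhydride at the carboxyl is hydrolysed on work-up); acetates survive AlCl3 where silyl ethers would not, and the ring B acetate makes ring B a poor partner for self-acylation.

Step 6
Reactants: 9 (R)-2-acetoxy-3-(4-acetoxyphenyl)propanoic acid; 5 2-bromo-5-methoxybenzene-1,3-diol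
Product: 11 (R)-2-acetoxy-3-(4-acetoxyphenyl)-1-(3-bromo-2,4-dihydroxy-6-methoxyphenyl)propan-1-one, via acid chloride 10 (not isolated)
Conditions: (COCl)2 (1.2 equiv), DMF (cat.), CH2Cl2, 0 °C → rt, evaporate; then 5, AlCl3 (3.5 equiv), CH2Cl2–MeNO2, 0 °C → rt; 1 M aq. HCl
Reagents that add atoms: none
Why: Acid chloride formation followed by Friedel–Crafts acylation of the aluminium phenoxide of 5 (direct C-acylation or O-acylation and Fries migration end at the same carbon); only two equivalent positions are open, so one regioisomer can form, with bromine between the two hydroxyls. The α-acetoxy stereocentre is expected to hold at 0 °C because the acetoxy group bridges the acylium ion, and the new carbonyl is tied up in a chelate with the ortho phenoxide, which disfavours cleavage of the methyl ether.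

Step 7
Reactants: 11 (R)-2-acetoxy-3-(4-acetoxyphenyl)-1-(3-bromo-2,4-dihydroxy-6-methoxyphenyl)propan-1-one
Product: 12 (R)-1-(3-bromo-2,4-dihydroxy-6-methoxyphenyl)-2-hydroxy-3-(4-hydroxyphenyl)propan-1-one
Conditions: HCl (1.25 M in MeOH), 0 °C → rt
Reagents that add atoms: none
Why: Acid-catalysed transesterification removes the aryl acetate and the activated α-keto acetate (and any acetyl that has moved to a ring A phenol) without forming the enolate that a base would, so the stereocentre next to the ketone is not put at risk.

Step 8
Reactants: 12 (R)-1-(3-bromo-2,4-dihydroxy-6-methoxyphenyl)-2-hydroxy-3-(4-hydroxyphenyl)propan-1-one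
Product: 13 (R)-1-[3-bromo-2-hydroxy-6-methoxy-4-(TBSO)phenyl]-2-(TBSO)-3-[4-(TBSO)phenyl]propan-1-one
Conditions: TBSCl (3.3 equiv), imidazole (7 equiv), DMF, 0 °C → rt
Reagents that add atoms: tert-butyldimethylsilyl chloride, CC(C)(C)[Si](C)(C)Cl
Why: Silylation of the two unhindered phenols and the secondary alcohol; the remaining phenol is hydrogen-bonded to the ketone and flanked by bromine and should stay free (chelation-controlled selective protection), leaving exactly the nucleophile needed in step 9.

Step 9
Reactants: 13 (R)-1-[3-bromo-2-hydroxy-6-methoxy-4-(TBSO)phenyl]-2-(TBSO)-3-[4-(TBSO)phenyl]propan-1-one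
Product: 14 (2R,3R)-8-bromo-5-methoxy-3,7-bis(TBSO)-2-[4-(TBSO)phenyl]chroman-4-one
Conditions: DDQ (1.2 equiv), 4 Å MS, 1,4-dioxane, rt → 60 °C
Reagents that add atoms: none
Why: DDQ forms a charge-transfer complex with the silyloxyphenyl ring and removes hydride from the benzylic CH2 (future C2), giving a cation delocalised as an O-silylated para-quinone methide paired with the hydroquinone anion. The chelated phenol oxygen on C8a adds to this carbon in a 6-exo-trig closure (the C2=C1' bond of the quinone methide form is exocyclic to the new ring), which forms O1–C2 and ring C, and the hydroquinone anion takes the phenolic proton. The closest known reaction type is the DDQ oxidative cyclisation of 2'-hydroxydihydrochalcones to flavanones, together with DDQ benzylic etherification of para-alkoxy alkylarenes. The new stereocentre C2 is controlled by C3 from D-tyrosine: in the chair-like transition state the aryl group and the C3 silyloxy group are both pseudo-equatorial, giving the 2,3-trans (2R) product, and any cis isomer can reopen through the same cation under the acidic hydroquinone and drain to trans. Site selectivity is secured because this CH2 is the only C–H benzylic to a donor ring, the C3–H next to the carbonyl is not hydridic, and ring A is deactivated by the acyl group and bromine with its one free hydroxyl locked in a hydrogen bond. The step needs capture of the cation by oxygen to be faster than loss of the C3 proton, which would give a silyloxy enone and erase C3; the phenol is held six atoms away and no base stronger than the hydroquinone anion is present. Further oxidation of 14 is held back because its O1 is a vinylogous ester oxygen and C3 bears an oxygen, which make C2–H poorly hydridic, and because DDQ is used in slight excess only. The C8 bromide is inert to DDQ, whereas a prenyl group ortho to the free phenol would itself be oxidised and cyclised.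

Step 10
Reactants: 14 (2R,3R)-8-bromo-5-methoxy-3,7-bis(TBSO)-2-[4-(TBSO)phenyl]chroman-4-one
Product: 15 (2R,3S,4S)-8-bromo-5-methoxy-3,7-bis(TBSO)-2-[4-(TBSO)phenyl]chroman-4-ol
Conditions: LiBH(s-Bu)3 (1.5 equiv), THF, −78 °C; aq. NH4Cl
Reagents that add atoms: none
Why: Ketone reduction under steric approach control: with the C2 aryl and C3 silyloxy groups equatorial, the bulky borohydride approaches C4 along the equatorial trajectory, anti to the neighbouring silyloxy group and away from the axial C2–H, and should give the axial 4β alcohol (3,4-cis, 4S); the aryl bromide and silyl ethers are inert at −78 °C.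

Step 11
Reactants: 15 (2R,3S,4S)-8-bromo-5-methoxy-3,7-bis(TBSO)-2-[4-(TBSO)phenyl]chroman-4-ol
Product: 16 (2R,3R,4S)-8-bromo-5-methoxy-3,4,7-tris(TBSO)-2-[4-(TBSO)phenyl]chroman
Conditions: TBSOTf (1.5 equiv), 2,6-lutidine (3 equiv), CH2Cl2, −78 → 0 °C
Reagents that add atoms: tert-butyldimethylsilyl triflate, CC(C)(C)[Si](C)(C)OS(=O)(=O)C(F)(F)F
Why: Silyl triflate silylation of the hindered axial benzylic alcohol under lutidine buffering, so no acid can ionise the C4–O bond; the hydroxyl must be masked before the organolithium step (the C3 descriptor changes from S to R only because of the new silicon on O4).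

Step 12
Reactants: 16 (2R,3R,4S)-8-bromo-5-methoxy-3,4,7-tris(TBSO)-2-[4-(TBSO)phenyl]chroman; 17 prenyl bromide (1-bromo-3-methylbut-2-ene)
Product: 20 (2R,3R,4S)-5-methoxy-8-(3-methylbut-2-enyl)-3,4,7-tris(TBSO)-2-[4-(TBSO)phenyl]chroman, via C8 aryllithium 18 (not isolated), via C8 arylcopper 19 (not isolated)
Conditions: t-BuLi (2.1 equiv), Et2O, −78 °C; CuBr·SMe2 (1.1 equiv), −78 → −40 °C; 17 (1.5 equiv), −40 → 0 °C
Reagents that add atoms: none
Why: Bromine–lithium exchange gives 18, transmetalation gives 19, and the arylcopper alkylates 17 at its primary carbon (SN2-type allylic substitution; the tertiary SN2' product is disfavoured on steric grounds). The exchange is run cold in ether and trapped with copper at once to outrun 1,3 migration of silicon from O7 to C8.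

Step 13
Reactants: 20 (2R,3R,4S)-5-methoxy-8-(3-methylbut-2-enyl)-3,4,7-tris(TBSO)-2-[4-(TBSO)phenyl]chroman
Product: 21 5-O-methyl-8-prenylafzelechin-4β-ol, (2R,3S,4S)-2-(4-hydroxyphenyl)-5-methoxy-8-(3-methylbut-2-enyl)chroman-3,4,7-triol
Conditions: TBAF (6 equiv), AcOH (6 equiv), THF, 0 °C → rt
Reagents that add atoms: none
Why: Fluoride cleavage of the two aryl and two alkyl silyl ethers; acetic acid buffers the phenoxides and alkoxides, so neither base-induced opening of ring C through a ring B quinone methide nor acid ionisation at C4 or cyclisation of the prenylphenol should occur.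

## Compound list

1 | 5-methoxyresorcinol (5-methoxybenzene-1,3-diol) | COc1cc(O)cc(O)c1 | starting material
2 | 1-methoxy-3,5-bis(methoxymethoxy)benzene | COCOc1cc(OC)cc(OCOC)c1 | intermediate
3 | [4-methoxy-2,6-bis(methoxymethoxy)phenyl]lithium | [Li]c1c(OCOC)cc(OC)cc1OCOC | intermediate (not isolated)
4 | 2-bromo-5-methoxy-1,3-bis(methoxymethoxy)benzene | COCOc1cc(OC)cc(OCOC)c1Br | intermediate
5 | 2-bromo-5-methoxybenzene-1,3-diol | COc1cc(O)c(Br)c(O)c1 | intermediate
6 | D-tyrosine | N[C@H](Cc1ccc(O)cc1)C(=O)O | starting material
7 | (S)-3-(4-hydroxybenzyl)oxiran-2-one (α-lactone) | O=C1O[C@H]1Cc1ccc(O)cc1 | intermediate (not isolated)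
8 | (R)-2-hydroxy-3-(4-hydroxyphenyl)propanoic acid | O[C@H](Cc1ccc(O)cc1)C(=O)O | intermediate
9 | (R)-2-acetoxy-3-(4-acetoxyphenyl)propanoic acid | CC(=O)O[C@H](Cc1ccc(OC(C)=O)cc1)C(=O)O | intermediate
10 | (R)-2-acetoxy-3-(4-acetoxyphenyl)propanoyl chloride | CC(=O)O[C@H](Cc1ccc(OC(C)=O)cc1)C(Cl)=O | intermediate (not isolated)
11 | (R)-2-acetoxy-3-(4-acetoxyphenyl)-1-(3-bromo-2,4-dihydroxy-6-methoxyphenyl)propan-1-one | COc1cc(O)c(Br)c(O)c1C(=O)[C@H](OC(C)=O)Cc1ccc(OC(C)=O)cc1 | intermediate
12 | (R)-1-(3-bromo-2,4-dihydroxy-6-methoxyphenyl)-2-hydroxy-3-(4-hydroxyphenyl)propan-1-one | COc1cc(O)c(Br)c(O)c1C(=O)[C@H](O)Cc1ccc(O)cc1 | intermediate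
13 | (R)-1-[3-bromo-2-hydroxy-6-methoxy-4-(TBSO)phenyl]-2-(TBSO)-3-[4-(TBSO)phenyl]propan-1-one | COc1cc(O[Si](C)(C)C(C)(C)C)c(Br)c(O)c1C(=O)[C@H](O[Si](C)(C)C(C)(C)C)Cc1ccc(O[Si](C)(C)C(C)(C)C)cc1 | intermediate (precursor of the key step)
14 | (2R,3R)-8-bromo-5-methoxy-3,7-bis(TBSO)-2-[4-(TBSO)phenyl]chroman-4-one | COc1cc(O[Si](C)(C)C(C)(C)C)c(Br)c2c1C(=O)[C@H](O[Si](C)(C)C(C)(C)C)[C@@H](c1ccc(O[Si](C)(C)C(C)(C)C)cc1)O2 | intermediate (product of the key step)
15 | (2R,3S,4S)-8-bromo-5-methoxy-3,7-bis(TBSO)-2-[4-(TBSO)phenyl]chroman-4-ol | COc1cc(O[Si](C)(C)C(C)(C)C)c(Br)c2c1[C@H](O)[C@H](O[Si](C)(C)C(C)(C)C)[C@@H](c1ccc(O[Si](C)(C)C(C)(C)C)cc1)O2 | intermediate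
16 | (2R,3R,4S)-8-bromo-5-methoxy-3,4,7-tris(TBSO)-2-[4-(TBSO)phenyl]chroman | COc1cc(O[Si](C)(C)C(C)(C)C)c(Br)c2c1[C@H](O[Si](C)(C)C(C)(C)C)[C@H](O[Si](C)(C)C(C)(C)C)[C@@H](c1ccc(O[Si](C)(C)C(C)(C)C)cc1)O2 | intermediate
17 | prenyl bromide (1-bromo-3-methylbut-2-ene) | CC(C)=CCBr | starting material
18 | C8 aryllithium of 16 (Li in place of Br) | COc1cc(O[Si](C)(C)C(C)(C)C)c([Li])c2c1[C@H](O[Si](C)(C)C(C)(C)C)[C@H](O[Si](C)(C)C(C)(C)C)[C@@H](c1ccc(O[Si](C)(C)C(C)(C)C)cc1)O2 | intermediate (not isolated)
19 | C8 arylcopper of 16 (Cu in place of Br) | COc1cc(O[Si](C)(C)C(C)(C)C)c([Cu])c2c1[C@H](O[Si](C)(C)C(C)(C)C)[C@H](O[Si](C)(C)C(C)(C)C)[C@@H](c1ccc(O[Si](C)(C)C(C)(C)C)cc1)O2 | intermediate (not isolated)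
20 | (2R,3R,4S)-5-methoxy-8-(3-methylbut-2-enyl)-3,4,7-tris(TBSO)-2-[4-(TBSO)phenyl]chroman | COc1cc(O[Si](C)(C)C(C)(C)C)c(CC=C(C)C)c2c1[C@H](O[Si](C)(C)C(C)(C)C)[C@H](O[Si](C)(C)C(C)(C)C)[C@@H](c1ccc(O[Si](C)(C)C(C)(C)C)cc1)O2 | intermediate
21 | 5-O-methyl-8-prenylafzelechin-4β-ol, (2R,3S,4S)-2-(4-hydroxyphenyl)-5-methoxy-8-(3-methylbut-2-enyl)chroman-3,4,7-triol | COc1cc(O)c(CC=C(C)C)c2c1[C@H](O)[C@H](O)[C@@H](c1ccc(O)cc1)O2 | target

## Step count and least certain steps

Total: 13 steps. Longest linear sequence: 11 steps (1 to 21 through steps 1–3 and 6–13); the branch from 6 has 10 steps (steps 4–13).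

Step 9 (key step). The most likely failure is loss of the C3 proton from the benzylic cation instead of capture by the phenol, which gives a silyloxy enone and destroys the only stereocentre the cation was meant to keep. Further dehydrogenation of the product and slow hydride abstraction are the other risks, because silyloxy is a weaker donor than methoxy and C2 is flanked by an oxygenated carbon. The fallback sets out from 5 and returns at 14; it makes O1–C2 by epoxide opening rather than C–H oxidation.
- Friedel–Crafts acetylation of 5 (AcCl, AlCl3) should give 1-(3-bromo-2,4-dihydroxy-6-methoxyphenyl)ethan-1-one F1.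
- Both phenols are protected (NaH, MOMCl) to give 1-[3-bromo-6-methoxy-2,4-bis(methoxymethoxy)phenyl]ethan-1-one F2.
- Claisen–Schmidt condensation with 4-(methoxymethoxy)benzaldehyde (KOH, EtOH) gives the E-chalcone F3.
- Julia–Colonna epoxidation (poly-L-leucine, urea–H2O2, DBU, THF) is expected to give the (2R,3S)-epoxy ketone F4.
- HCl in MeOH removes the three acetals, and the freed phenol next to the ketone opens the epoxide at the benzylic carbon (6-endo) to give (2R,3R)-8-bromo-3,7-dihydroxy-2-(4-hydroxyphenyl)-5-methoxychroman-4-one F5.
- TBSCl and imidazole in DMF convert F5 into 14.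

Step 6. The likely failures are partial racemisation of the carbon next to the acyl group (enolisation of the aluminium-bound ketone or ketene formation from 10), O-acylation that stops short of migrating to carbon, and cleavage of the methyl ether by AlCl3. The fallback sets out from 4 and 8 and returns at 12; it makes the C4–C4a bond with a ring A nucleophile.
- NIS in MeCN iodinates one of the two equivalent open positions of 4 to give 2-bromo-4-iodo-5-methoxy-1,3-bis(methoxymethoxy)benzene F6.
- Iodine–magnesium exchange with iPrMgCl·LiCl (THF, −40 °C), selective for C–I over C–Br, gives [3-bromo-6-methoxy-2,4-bis(methoxymethoxy)phenyl]magnesium chloride F7.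
- Acid 8 is coupled with MeNHOMe·HCl (EDC, HOBt, i-Pr2NEt) to (R)-2-hydroxy-3-(4-hydroxyphenyl)-N-methoxy-N-methylpropanamide F8, which is silylated (TBSCl, imidazole) to the bis(silyl) Weinreb amide F9.
- F7 adds once to F9 to give (R)-1-[3-bromo-6-methoxy-2,4-bis(methoxymethoxy)phenyl]-2-(TBSO)-3-[4-(TBSO)phenyl]propan-1-one F10.
- HCl in MeOH removes both acetals and both silyl groups and gives 12.

Step 12. The likely failure is migration of the silyl group from O7 to the lithiated C8 (a 1,3 retro-Brook shift) before copper traps 18. Protonation of 18 and attack at the tertiary end of 17 are lesser risks. The fallback sets out from 16 and returns at 20 and uses no organolithium.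
- Stille coupling of 16 with allyltributylstannane (Pd2(dba)3, P(t-Bu)3, CsF, dioxane, 90 °C) gives (2R,3R,4S)-8-allyl-5-methoxy-3,4,7-tris(TBSO)-2-[4-(TBSO)phenyl]chroman F11.
- Cross-metathesis with 2-methylbut-2-ene (second-generation Grubbs catalyst, CH2Cl2, 40 °C) turns the allyl group into prenyl and gives 20.

Step 10. The likely failure is poor facial selectivity: the peri methoxy group and the C3 silyloxy group both crowd the equatorial trajectory, so some axial attack and the 4α epimer may result. The fallback sets out from 14 and returns at 15; it sets C4 by substitution rather than by reduction.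
- NaBH4 in MeOH–THF, which prefers axial attack, gives the equatorial alcohol (2R,3S,4R)-8-bromo-5-methoxy-3,7-bis(TBSO)-2-[4-(TBSO)phenyl]chroman-4-ol F12.
- Mitsunobu reaction with benzoic acid (PPh3, DIAD, THF) gives the 4β benzoate (2R,3R,4S)-8-bromo-5-methoxy-3,7-bis(TBSO)-2-[4-(TBSO)phenyl]chroman-4-yl benzoate F13. Whether the displacement runs with inversion or through the ring A-stabilised cation, the carboxylate is expected to enter pseudo-axially, trans to the C2 aryl group.
- i-Bu2AlH (CH2Cl2, −78 °C) cleaves the benzoate without touching the aryl silyl ethers and gives 15.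

## Further compounds

F1 | step 9 | 1-(3-bromo-2,4-dihydroxy-6-methoxyphenyl)ethan-1-one | COc1cc(O)c(Br)c(O)c1C(C)=O
F2 | step 9 | 1-[3-bromo-6-methoxy-2,4-bis(methoxymethoxy)phenyl]ethan-1-one | COCOc1cc(OC)c(C(C)=O)c(OCOC)c1Br
F3 | step 9 | (E)-1-[3-bromo-6-methoxy-2,4-bis(methoxymethoxy)phenyl]-3-[4-(methoxymethoxy)phenyl]prop-2-en-1-one | COCOc1ccc(/C=C/C(=O)c2c(OC)cc(OCOC)c(Br)c2OCOC)cc1
F4 | step 9 | [3-bromo-6-methoxy-2,4-bis(methoxymethoxy)phenyl][(2R,3S)-3-[4-(methoxymethoxy)phenyl]oxiran-2-yl]methanone | COCOc1cc(OC)c(C(=O)[C@@H]2O[C@H]2c2ccc(OCOC)cc2)c(OCOC)c1Br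
F5 | step 9 | (2R,3R)-8-bromo-3,7-dihydroxy-2-(4-hydroxyphenyl)-5-methoxychroman-4-one | COc1cc(O)c(Br)c2c1C(=O)[C@H](O)[C@@H](c1ccc(O)cc1)O2
F6 | step 6 | 2-bromo-4-iodo-5-methoxy-1,3-bis(methoxymethoxy)benzene | COCOc1cc(OC)c(I)c(OCOC)c1Br
F7 | step 6 | [3-bromo-6-methoxy-2,4-bis(methoxymethoxy)phenyl]magnesium chloride | COCOc1cc(OC)c([Mg]Cl)c(OCOC)c1Br
F8 | step 6 | (R)-2-hydroxy-3-(4-hydroxyphenyl)-N-methoxy-N-methylpropanamide | CON(C)C(=O)[C@H](O)Cc1ccc(O)cc1
F9 | step 6 | (R)-2-(TBSO)-3-[4-(TBSO)phenyl]-N-methoxy-N-methylpropanamide | CON(C)C(=O)[C@H](O[Si](C)(C)C(C)(C)C)Cc1ccc(O[Si](C)(C)C(C)(C)C)cc1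
F10 | step 6 | (R)-1-[3-bromo-6-methoxy-2,4-bis(methoxymethoxy)phenyl]-2-(TBSO)-3-[4-(TBSO)phenyl]propan-1-one | COCOc1cc(OC)c(C(=O)[C@H](O[Si](C)(C)C(C)(C)C)Cc2ccc(O[Si](C)(C)C(C)(C)C)cc2)c(OCOC)c1Br
F11 | step 12 | (2R,3R,4S)-8-allyl-5-methoxy-3,4,7-tris(TBSO)-2-[4-(TBSO)phenyl]chroman | COc1cc(O[Si](C)(C)C(C)(C)C)c(CC=C)c2c1[C@H](O[Si](C)(C)C(C)(C)C)[C@H](O[Si](C)(C)C(C)(C)C)[C@@H](c1ccc(O[Si](C)(C)C(C)(C)C)cc1)O2
F12 | step 10 | (2R,3S,4R)-8-bromo-5-methoxy-3,7-bis(TBSO)-2-[4-(TBSO)phenyl]chroman-4-ol | COc1cc(O[Si](C)(C)C(C)(C)C)c(Br)c2c1[C@@H](O)[C@H](O[Si](C)(C)C(C)(C)C)[C@@H](c1ccc(O[Si](C)(C)C(C)(C)C)cc1)O2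
F13 | step 10 | (2R,3R,4S)-8-bromo-5-methoxy-3,7-bis(TBSO)-2-[4-(TBSO)phenyl]chroman-4-yl benzoate | COc1cc(O[Si](C)(C)C(C)(C)C)c(Br)c2c1[C@H](OC(=O)c1ccccc1)[C@H](O[Si](C)(C)C(C)(C)C)[C@@H](c1ccc(O[Si](C)(C)C(C)(C)C)cc1)O2
A1 | alternative 1 | trans-2,3-epoxide of the tetrasilylated 1,3-diarylpropan-1-ol (C2–C3 epoxide, silyl ether at C4, flavan numbering) | COc1cc(O[Si](C)(C)C(C)(C)C)c(CC=C(C)C)c(O[Si](C)(C)C(C)(C)C)c1[C@H](O[Si](C)(C)C(C)(C)C)[C@@H]1O[C@H]1c1ccc(O[Si](C)(C)C(C)(C)C)cc1
A2 | alternative 1 | (S)-2-[6-methoxy-3-(3-methylbut-2-enyl)-2,4-bis(TBSO)phenyl]-2-(TBSO)acetaldehyde | COc1cc(O[Si](C)(C)C(C)(C)C)c(CC=C(C)C)c(O[Si](C)(C)C(C)(C)C)c1[C@H](O[Si](C)(C)C(C)(C)C)C=O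
A3 | alternative 1 | [4-(TBSO)benzyl]dimethylsulfonium bromide | C[S+](C)Cc1ccc(O[Si](C)(C)C(C)(C)C)cc1.[Br-]
A4 | alternative 2 | 3,4-O-isopropylidene-7,4'-bis-O-TBS 5-O-methyl-8-prenylafzelechin-4β-ol | COc1cc(O[Si](C)(C)C(C)(C)C)c(CC=C(C)C)c2c1[C@@H]1OC(C)(C)O[C@@H]1[C@@H](c1ccc(O[Si](C)(C)C(C)(C)C)cc1)O2
A5 | alternative 2 | N-hydroxyphthalimide ester of the trans-dioxolane acid carrying the C2 aryl ether to the ring A aryl bromide | COc1cc(O[Si](C)(C)C(C)(C)C)c(CC=C(C)C)c(O[C@H](c2ccc(O[Si](C)(C)C(C)(C)C)cc2)[C@H]2OC(C)(C)O[C@@H]2C(=O)ON2C(=O)c3ccccc3C2=O)c1Br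
A6 | alternative 2 | (2S,3S)-tartaric acid | OC(=O)[C@@H](O)[C@H](O)C(=O)O
A7 | alternative 3 | 4'-O-TBS 5-O-methyl-8-prenylafzelechin-4β-ol | COc1cc(O)c(CC=C(C)C)c2c1[C@H](O)[C@H](O)[C@@H](c1ccc(O[Si](C)(C)C(C)(C)C)cc1)O2
A8 | alternative 3 | 5-methoxy-2-(3-methylbut-2-enyl)benzene-1,3-diol | COc1cc(O)c(CC=C(C)C)c(O)c1
A9 | alternative 3 | (2R,3S)-3-[4-(TBSO)phenyl]oxirane-2-carbaldehyde | O=C[C@@H]1O[C@H]1c1ccc(O[Si](C)(C)C(C)(C)C)cc1
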